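**Retrosynthetic overview**

1. The target is read as a normal labdane: 6α-[(2R)-2-methylbutanoyloxy]labda-7,13-dien-16,15-olid-17-oic acid (5α-H, 9α-H, 10β-CH3). Late disconnections are the tert-butyl ester, the C12–C13 bond to an intact bromobutenolide, the C6–O acyl bond (made with inversion), and the C7=C8 unsaturation.
2. Key disconnection: the bonds C3–C4 and C5–C10 are formed together by an intramolecular [4+2] cycloaddition, so rings A and B close in one operation from an acyclic trienone.
3. Enabling feature: the C6 oxygen of ring B sits next to the ring-fusion carbon C5 and one bond further from the gem-dimethyl carbon C4. At the ketone level it makes C4=C5 an enone dienophile inside the future ring B and leaves C5 epimerisable; ring A (C1–C3) is unfunctionalised, so C10=C1–C2=C3 can serve as the diene.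
4. Temporary groups: a phenylsulfanyl group on C1 (stereocontrol, removed with the C1=C2 bond by Raney Ni) and a second ester on C8 (reactivity, removed by Krapcho reaction).
5. The trienone comes from three pieces: an enynol-derived sulfanyl trienyl carbonate (C1–C3, C9–C12, C20), tert-butyl methyl malonate (C8, C17; Ir-catalysed allylic alkylation sets C9), and a bromoketone from mesityl oxide (C4–C7, C18, C19). Ring order: A and B together (step 7); the butenolide ring is attached last.

Key step: step 7

Remark: labdane numbering is used for all bicyclic compounds (α = face of H5, β = face of C20), and simple salts of numbered compounds (alkoxides, enolates, acetylides) are not numbered separately.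

**Step 1**
Reactants: 1 (2E)-pent-2-en-4-yn-1-ol
Product: 2 (2E)-5-(phenylsulfanyl)pent-2-en-4-yn-1-ol
Conditions: n-BuLi (2.1 equiv), THF, −78 °C; PhSSPh, −78 °C → rt; aq. NH4Cl
Reagents that add atoms: diphenyl disulfide, c1ccccc1SSc1ccccc1
Why: Electrophilic sulfenylation of the alkynyllithium of the dianion by the disulfide should give the 1-alkynyl sulfide while the alkoxide stays inert.

**Step 2**
Reactants: 2 (2E)-5-(phenylsulfanyl)pent-2-en-4-yn-1-ol; 3 bromoethene (vinyl bromide)
Product: 6 (2E,4Z)-4-methyl-5-(phenylsulfanyl)hepta-2,4,6-trien-1-ol, via alkenylcopper 4 (not isolated), via alkenylzinc bromide 5 (not isolated)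
Conditions: MeMgBr (1.0 equiv), THF, −40 °C; MeCu·MgBr2 (from MeMgBr and CuBr·SMe2, 1.5 equiv), THF/Me2S, −40 → 0 °C; ZnBr2, Pd(PPh3)4 (5 mol %), vinyl bromide, 0 °C → rt
Reagents that add atoms: methylmagnesium bromide, C[Mg]Br
Why: syn-Carbocupration of the 1-alkynyl sulfide puts copper on the sulfur-bearing carbon and the new methyl (C20) cis to it, and Negishi-type Pd-catalysed vinylation after Cu→Zn exchange goes with retention, so the 4Z geometry (vinyl cis to methyl, sulfur cis to the allylic-alcohol arm) follows from the syn addition.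

**Step 3**
Reactants: 6 (2E,4Z)-4-methyl-5-(phenylsulfanyl)hepta-2,4,6-trien-1-ol
Product: 7 methyl (2E,4Z)-4-methyl-5-(phenylsulfanyl)hepta-2,4,6-trien-1-yl carbonate
Conditions: ClCO2Me, pyridine, CH2Cl2, 0 °C
Reagents that add atoms: methyl chloroformate, COC(=O)Cl
Why: Acylation of the primary allylic alcohol (carbonate formation) installs the leaving group for the allylic substitution.

**Step 4**
Reactants: 8 mesityl oxide (4-methylpent-3-en-2-one)
Product: 10 1-bromo-4-methylpent-3-en-2-one, via silyl dienol ether 9 (not isolated)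
Conditions: LiN(i-Pr)2, THF, −78 °C; TMSCl; then NBS, THF, −78 → 0 °C
Reagents that add atoms: N-bromosuccinimide, O=C1CCC(=O)N1Br
Why: Kinetic deprotonation at the methyl side gives the 2-silyloxy diene, which NBS should brominate at the terminal enol carbon (α′-halogenation of a silyl enol ether).

**Step 5**
Reactants: 7 methyl (2E,4Z)-4-methyl-5-(phenylsulfanyl)hepta-2,4,6-trien-1-yl carbonate; 11 tert-butyl methyl malonate
Product: 12 tert-butyl methyl 2-[(3S,4Z)-4-methyl-5-(phenylsulfanyl)hepta-1,4,6-trien-3-yl]propanedioate (epimers at the malonate carbon)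
Conditions: [Ir(cod)Cl]2 (2 mol %), O,O′-(1,1′-binaphthalene-2,2′-diyl) N,N-bis(1-phenylethyl)phosphoramidite (4 mol %, the enantiomer that gives 3S), TBD (8 mol %), THF, rt
Reagents that add atoms: none
Why: Ir-catalysed asymmetric allylic alkylation should deliver the malonate to the dienyl-substituted allyl terminus (branched product), with the ligand antipode chosen by the established model to set C9 as S in this numbering; this is the only stereocentre the ring system imports, and the malonate-carbon epimers are erased later.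

**Step 6**
Reactants: 12 tert-butyl methyl 2-[(3S,4Z)-4-methyl-5-(phenylsulfanyl)hepta-1,4,6-trien-3-yl]propanedioate; 10 1-bromo-4-methylpent-3-en-2-one
Product: 13 tert-butyl methyl 2-[(3S,4Z)-4-methyl-5-(phenylsulfanyl)hepta-1,4,6-trien-3-yl]-2-(4-methyl-2-oxopent-3-en-1-yl)propanedioate (C8 epimers)
Conditions: NaH, THF/DMF, 0 °C; then 10, 0 °C → rt
Reagents that add atoms: none
Why: Malonic ester alkylation (SN2 of the sodium malonate on the reactive α-bromo ketone) forms the C7–C8 bond and the temporary quaternary C8 without touching C9.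

**Step 7**
Reactants: 13 tert-butyl methyl 2-[(3S,4Z)-4-methyl-5-(phenylsulfanyl)hepta-1,4,6-trien-3-yl]-2-(4-methyl-2-oxopent-3-en-1-yl)propanedioate
Product: 15 tert-butyl methyl 4,4,10β-trimethyl-6-oxo-1-(phenylsulfanyl)-9β-vinyl-5αH-octal-1-ene-8,8-dicarboxylate (trans-fused), via cis-fused adduct 14 (not isolated)
Conditions: Me2AlCl (2.5 equiv), CH2Cl2, −78 → −20 °C; 1 M HCl; then DBU (20 mol %), CH2Cl2, rt
Reagents that add atoms: none
Why: Coordination of Me2AlCl to the C6 ketone makes the β,β-dimethyl enone C4=C5 the dienophile of an intramolecular Diels–Alder reaction with the 2-sulfanyl diene C10=C1–C2=C3; the [4+2] is concerted but asynchronous, the unhindered diene terminus C3 bonding first to the electrophilic gem-dimethyl carbon C4 and C10 then to C5. The closest known reaction type is the Lewis-acid-promoted type 1 intramolecular Diels–Alder reaction of 1,7,9-decatrien-3-ones. Ring A is closed by the cycloaddition itself (both new σ bonds, suprafacial on diene and dienophile), and ring B is closed as the six-membered tether ring by the C5–C10 bond (fused mode, four-atom tether C6–C9). The quaternary stereocentre C10 is controlled by C9: allylic 1,3-strain with the C1 phenylsulfanyl group holds H9 in the diene plane, so the tether carbon C8 delivers the dienophile to one face of C10 while the vinyl group C11 lies on the other, which places C11 and the C20 methyl cis on ring B for an exo or an endo tether alike; C4 is not stereogenic, and C5, α to the C6 ketone, is set thermodynamically when DBU converts the cis-fused adduct 14 into the trans-decalone 15. The step therefore needs only diene π-facial selectivity, secured by the sulfanyl group, and enough reactivity, supplied by the Lewis acid, the geminal diester (Thorpe–Ingold effect) and the matched polarisation of C3 and C4.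

**Step 8**
Reactants: 15 tert-butyl methyl 4,4,10β-trimethyl-6-oxo-1-(phenylsulfanyl)-9β-vinyl-5αH-octal-1-ene-8,8-dicarboxylate
Product: 16 tert-butyl 4,4,10β-trimethyl-6-oxo-1-(phenylsulfanyl)-9β-vinyl-5αH-octal-1-ene-8-carboxylate (C8 epimers)
Conditions: LiCl, DMSO, H2O (2 equiv), 140 °C
Reagents that add atoms: none
Why: Krapcho dealkoxycarbonylation: chloride attacks the methyl but not the tert-butyl ester, the carboxylate loses CO2 and the enolate is protonated; the C8 configuration is irrelevant because C8 becomes sp2 in step 12.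

**Step 9**
Reactants: 16 tert-butyl 4,4,10β-trimethyl-6-oxo-1-(phenylsulfanyl)-9β-vinyl-5αH-octal-1-ene-8-carboxylate
Product: 18 tert-butyl 9β-(2-hydroxyethyl)-4,4,10β-trimethyl-6-oxo-1-(phenylsulfanyl)-5αH-octal-1-ene-8-carboxylate, via alkylborane 17 (not isolated)
Conditions: 9-BBN-H (1.2 equiv), THF, 0 °C → rt; then Me3NO·2H2O, THF, 60 °C
Reagents that add atoms: trimethylamine N-oxide, C[N+](C)(C)[O-]
Why: Anti-Markovnikov hydroboration by 9-BBN should pick the only monosubstituted alkene over the trisubstituted vinyl sulfide and the doubly neopentyl C6 ketone, and amine-oxide oxidation of the borane leaves the sulfide untouched.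

**Step 10**
Reactants: 18 tert-butyl 9β-(2-hydroxyethyl)-4,4,10β-trimethyl-6-oxo-1-(phenylsulfanyl)-5αH-octal-1-ene-8-carboxylate
Product: 19 tert-butyl 9β-(2-hydroxyethyl)-4,4,10β-trimethyl-6-oxo-5αH-decalin-8-carboxylate
Conditions: Raney Ni (W-2, excess), H2 (1 atm), EtOH, rt
Reagents that add atoms: none
Why: Raney nickel hydrogenolysis of the vinyl sulfide with saturation of C1=C2 removes the control group and leaves ring A as in the target (C1 becomes CH2, so no stereocentre forms), while the hindered ketone and the ester should survive.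

**Step 11**
Reactants: 19 tert-butyl 9β-(2-hydroxyethyl)-4,4,10β-trimethyl-6-oxo-5αH-decalin-8-carboxylate
Product: 20 tert-butyl 9β-(2-chloroethyl)-4,4,10β-trimethyl-6-oxo-5αH-decalin-8-carboxylate
Conditions: PPh3, NCS, CH2Cl2, 0 °C → rt
Reagents that add atoms: N-chlorosuccinimide, O=C1CCC(=O)N1Cl
Why: Appel-type chlorination turns the primary alcohol into a robust handle for the later C12–C13 coupling.

**Step 12**
Reactants: 20 tert-butyl 9β-(2-chloroethyl)-4,4,10β-trimethyl-6-oxo-5αH-decalin-8-carboxylate
Product: 22 tert-butyl 9β-(2-chloroethyl)-4,4,10β-trimethyl-6-oxo-5αH-octal-7-ene-8-carboxylate, via silyl enol ether 21 (not isolated)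
Conditions: LiN(i-Pr)2, TMSCl, THF, −78 °C; solvent change; Pd(OAc)2 (1.1 equiv), MeCN, rt
Reagents that add atoms: none
Why: Saegusa–Ito dehydrogenation: enolisation can only go toward C7 (C5 lies between two quaternary carbons) and β-hydride elimination takes C8–H, giving the C7=C8 enone under neutral conditions that should not epimerise the γ-stereocentre C9.

**Step 13**
Reactants: 22 tert-butyl 9β-(2-chloroethyl)-4,4,10β-trimethyl-6-oxo-5αH-octal-7-ene-8-carboxylate
Product: 23 tert-butyl 9β-(2-chloroethyl)-6β-hydroxy-4,4,10β-trimethyl-5αH-octal-7-ene-8-carboxylate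
Conditions: NaBH4, CeCl3·7H2O, MeOH, −78 °C
Reagents that add atoms: none
Why: Luche 1,2-reduction; hydride should add from the α face because the β face of C6 is screened by the axial C20 and 4β-methyl groups, giving the 6β-alcohol.

**Step 14**
Reactants: 23 tert-butyl 9β-(2-chloroethyl)-6β-hydroxy-4,4,10β-trimethyl-5αH-octal-7-ene-8-carboxylate; 24 (2R)-2-methylbutanoic acid
Product: 25 tert-butyl 9β-(2-chloroethyl)-4,4,10β-trimethyl-6α-[(2R)-2-methylbutanoyloxy]-5αH-octal-7-ene-8-carboxylate
Conditions: PPh3, DIAD, toluene, 0 °C → rt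
Reagents that add atoms: none
Why: Mitsunobu esterification with inversion: the carboxylate enters from the open α face to give the 6α ester, and the stereocentre of the acid is not involved.

**Step 15**
Reactants: 25 tert-butyl 9β-(2-chloroethyl)-4,4,10β-trimethyl-6α-[(2R)-2-methylbutanoyloxy]-5αH-octal-7-ene-8-carboxylate; 26 3-bromofuran-2(5H)-one
Product: 28 tert-butyl 6α-[(2R)-2-methylbutanoyloxy]labda-7,13-dien-16,15-olid-17-oate, via alkyl iodide 27 (not isolated)
Conditions: NaI (1.0 equiv), NiCl2(dme) (10 mol %), 4,4′-di-tert-butyl-2,2′-bipyridine (10 mol %), Zn dust (2 equiv), DMA, 50 °C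
Reagents that add atoms: none
Why: Finkelstein exchange followed by nickel-catalysed reductive cross-electrophile coupling of the primary alkyl iodide with the alkenyl bromide forms C12–C13 and brings in the butenolide intact; no stereocentre is formed and the esters should be tolerated.

**Step 16**
Reactants: 28 tert-butyl 6α-[(2R)-2-methylbutanoyloxy]labda-7,13-dien-16,15-olid-17-oate
Product: 29 6α-[(2R)-2-methylbutanoyloxy]labda-7,13-dien-16,15-olid-17-oic acid (5S,6S,9R,10R)
Conditions: TFA/CH2Cl2 (1:4), 0 °C → rt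
Reagents that add atoms: none
Why: Acidolysis of the tert-butyl ester (loss of isobutene) frees the C17 acid without affecting the C6 ester, the butenolide or any stereocentre.

**Compound list**

1 | (2E)-pent-2-en-4-yn-1-ol | OC/C=C/C#C | starting material
2 | (2E)-5-(phenylsulfanyl)pent-2-en-4-yn-1-ol | OC/C=C/C#CSc1ccccc1 | intermediate
3 | bromoethene (vinyl bromide) | C=CBr | starting material
4 | alkenylcopper from syn addition of CH3–Cu across the alkyne of 2 (Cu geminal to SPh and cis to the new methyl), as bromomagnesium alkoxide | Br[Mg]OC/C=C/C(C)=C(/[Cu])Sc1ccccc1 | intermediate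
5 | corresponding alkenylzinc bromide, same geometry | Br[Mg]OC/C=C/C(C)=C(/[Zn]Br)Sc1ccccc1 | intermediate
6 | (2E,4Z)-4-methyl-5-(phenylsulfanyl)hepta-2,4,6-trien-1-ol | OC/C=C/C(C)=C(/C=C)Sc1ccccc1 | intermediate
7 | methyl (2E,4Z)-4-methyl-5-(phenylsulfanyl)hepta-2,4,6-trien-1-yl carbonate | COC(=O)OC/C=C/C(C)=C(/C=C)Sc1ccccc1 | intermediate
8 | mesityl oxide (4-methylpent-3-en-2-one) | CC(=O)C=C(C)C | starting material
9 | trimethyl[(4-methylpenta-1,3-dien-2-yl)oxy]silane | C=C(O[Si](C)(C)C)C=C(C)C | intermediate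
10 | 1-bromo-4-methylpent-3-en-2-one | BrCC(=O)C=C(C)C | intermediate
11 | tert-butyl methyl malonate | COC(=O)CC(=O)OC(C)(C)C | starting material
12 | tert-butyl methyl 2-[(3S,4Z)-4-methyl-5-(phenylsulfanyl)hepta-1,4,6-trien-3-yl]propanedioate | C=C/C(Sc1ccccc1)=C(\C)[C@@H](C=C)C(C(=O)OC)C(=O)OC(C)(C)C | intermediate
13 | tert-butyl methyl 2-[(3S,4Z)-4-methyl-5-(phenylsulfanyl)hepta-1,4,6-trien-3-yl]-2-(4-methyl-2-oxopent-3-en-1-yl)propanedioate | C=C/C(Sc1ccccc1)=C(\C)[C@@H](C=C)C(CC(=O)C=C(C)C)(C(=O)OC)C(=O)OC(C)(C)C | intermediate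
14 | cis-fused adduct: tert-butyl methyl 4,4,10β-trimethyl-6-oxo-1-(phenylsulfanyl)-9β-vinyl-5βH-octal-1-ene-8,8-dicarboxylate | O=C1CC(C(=O)OC)(C(=O)OC(C)(C)C)[C@H](C=C)[C@@]2(C)C(Sc3ccccc3)=CCC(C)(C)[C@@H]12 | intermediate
15 | trans-fused adduct: tert-butyl methyl 4,4,10β-trimethyl-6-oxo-1-(phenylsulfanyl)-9β-vinyl-5αH-octal-1-ene-8,8-dicarboxylate | O=C1CC(C(=O)OC)(C(=O)OC(C)(C)C)[C@H](C=C)[C@@]2(C)C(Sc3ccccc3)=CCC(C)(C)[C@H]12 | intermediate
16 | tert-butyl 4,4,10β-trimethyl-6-oxo-1-(phenylsulfanyl)-9β-vinyl-5αH-octal-1-ene-8-carboxylate (C8 epimers) | O=C1CC(C(=O)OC(C)(C)C)[C@H](C=C)[C@@]2(C)C(Sc3ccccc3)=CCC(C)(C)[C@H]12 | intermediate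
17 | B-alkyl-9-borabicyclo[3.3.1]nonane adduct of 16 (boron on C12) | O=C1CC(C(=O)OC(C)(C)C)[C@H](CCB3C4CCCC3CCC4)[C@@]2(C)C(Sc3ccccc3)=CCC(C)(C)[C@H]12 | intermediate
18 | tert-butyl 9β-(2-hydroxyethyl)-4,4,10β-trimethyl-6-oxo-1-(phenylsulfanyl)-5αH-octal-1-ene-8-carboxylate | O=C1CC(C(=O)OC(C)(C)C)[C@H](CCO)[C@@]2(C)C(Sc3ccccc3)=CCC(C)(C)[C@H]12 | intermediate
19 | tert-butyl 9β-(2-hydroxyethyl)-4,4,10β-trimethyl-6-oxo-5αH-decalin-8-carboxylate | O=C1CC(C(=O)OC(C)(C)C)[C@H](CCO)[C@@]2(C)CCCC(C)(C)[C@H]12 | intermediate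
20 | tert-butyl 9β-(2-chloroethyl)-4,4,10β-trimethyl-6-oxo-5αH-decalin-8-carboxylate | O=C1CC(C(=O)OC(C)(C)C)[C@H](CCCl)[C@@]2(C)CCCC(C)(C)[C@H]12 | intermediate
21 | tert-butyl 9β-(2-chloroethyl)-4,4,10β-trimethyl-6-(trimethylsilyloxy)-5αH-octal-6-ene-8-carboxylate | C[Si](C)(C)OC1=CC(C(=O)OC(C)(C)C)[C@H](CCCl)[C@@]2(C)CCCC(C)(C)[C@H]12 | intermediate
22 | tert-butyl 9β-(2-chloroethyl)-4,4,10β-trimethyl-6-oxo-5αH-octal-7-ene-8-carboxylate | O=C1C=C(C(=O)OC(C)(C)C)[C@H](CCCl)[C@@]2(C)CCCC(C)(C)[C@H]12 | intermediate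
23 | tert-butyl 9β-(2-chloroethyl)-6β-hydroxy-4,4,10β-trimethyl-5αH-octal-7-ene-8-carboxylate | O[C@@H]1C=C(C(=O)OC(C)(C)C)[C@H](CCCl)[C@@]2(C)CCCC(C)(C)[C@H]12 | intermediate
24 | (2R)-2-methylbutanoic acid | CC[C@@H](C)C(=O)O | starting material
25 | tert-butyl 9β-(2-chloroethyl)-4,4,10β-trimethyl-6α-[(2R)-2-methylbutanoyloxy]-5αH-octal-7-ene-8-carboxylate | CC[C@@H](C)C(=O)O[C@H]1C=C(C(=O)OC(C)(C)C)[C@H](CCCl)[C@@]2(C)CCCC(C)(C)[C@H]12 | intermediate
26 | 3-bromofuran-2(5H)-one | O=C1OCC=C1Br | starting material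
27 | tert-butyl 9β-(2-iodoethyl)-4,4,10β-trimethyl-6α-[(2R)-2-methylbutanoyloxy]-5αH-octal-7-ene-8-carboxylate | CC[C@@H](C)C(=O)O[C@H]1C=C(C(=O)OC(C)(C)C)[C@H](CCI)[C@@]2(C)CCCC(C)(C)[C@H]12 | intermediate
28 | tert-butyl 6α-[(2R)-2-methylbutanoyloxy]labda-7,13-dien-16,15-olid-17-oate | CC[C@@H](C)C(=O)O[C@H]1C=C(C(=O)OC(C)(C)C)[C@H](CCC2=CCOC2=O)[C@@]2(C)CCCC(C)(C)[C@H]12 | intermediate
29 | 6α-[(2R)-2-methylbutanoyloxy]labda-7,13-dien-16,15-olid-17-oic acid (5S,6S,9R,10R) | CC[C@@H](C)C(=O)O[C@H]1C=C(C(=O)O)[C@H](CCC2=CCOC2=O)[C@@]2(C)CCCC(C)(C)[C@H]12 | target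

**Step count and risks**

Total step count: 16. Longest linear sequence: 15 steps (steps 1–3 and 5–16); step 4 is a one-step branch.

Steps most likely to fail:

Step 7. The cycloaddition joins a β,β-dimethyl enone to a fully substituted diene terminus and may be too slow at temperatures the sulfanyl diene and the tert-butyl ester tolerate, so Lewis-acid-induced oligomerisation or ester cleavage could outrun ring closure. The fallback sets out from 13 and returns at 15, replacing Lewis-acid activation by a cationic dienophile. The ketone of 13 is treated with 1,2-bis(trimethylsilyloxy)ethane and catalytic TMSOTf (CH2Cl2, −78 °C) to give the 1,3-dioxolane of triene 13 F1. Under the same catalyst F1 ionises reversibly to an alkoxy-stabilised allyl cation, a much stronger dienophile, and should undergo the cationic Diels–Alder reaction at low temperature to the dioxolane of the bicyclic adduct F2 (C5 epimers). PPTS in wet acetone followed by DBU would remove the ketal and equilibrate C5 to give 15.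

Step 14. At the neopentyl-like allylic C6 the oxyphosphonium intermediate may eliminate toward C5 (diene formation), or the substitution may stall. The fallback sets out from 23 and returns at 25, using thermodynamic epimerisation instead of invertive substitution. Alcohol 23 is equilibrated through its enone 22 by Meerwein–Ponndorf–Verley/Oppenauer hydride transfer (Al(O-i-Pr)3, i-PrOH, a little acetone, toluene, 60 °C). This should convert the pseudo-axial 6β-alcohol, which suffers 1,3-diaxial contacts with the C20 and 4β-methyl groups, into the pseudo-equatorial 6α-alcohol F3. Steglich esterification of F3 with 24 (DCC, DMAP, CH2Cl2) then gives 25 with retention.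

Step 15. Reduction or homocoupling of the alkyl partner, or reduction of the bromobutenolide by zinc, may compete with cross-coupling. The fallback sets out from 25 and returns at 28, using enolate alkylation instead of cross-coupling. Chloride 25 is converted to iodide 27 (NaI, acetone, reflux; isolated in this case). Iodide 27 alkylates the lithium enolate of commercially available 3-(phenylsulfanyl)oxolan-2-one (LiN(i-Pr)2, THF/DMPU, −78 → 0 °C) to give the α-alkyl-α-(phenylsulfanyl) lactone F4. Oxidation with mCPBA (1 equiv, −78 °C) gives the sulfoxide F5, whose thermal syn-elimination toward the ring CH2 (toluene, 100 °C, CaCO3) should give butenolide 28.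

**Further compounds**

F1 | step 7 | 1,3-dioxolane of triene 13 (ketal at C6) | C=C/C(Sc1ccccc1)=C(\C)[C@@H](C=C)C(CC1(C=C(C)C)OCCO1)(C(=O)OC)C(=O)OC(C)(C)C
F2 | step 7 | 1,3-dioxolane (at C6) of the bicyclic adduct, C5 epimers | O1CCOC12CC(C(=O)OC)(C(=O)OC(C)(C)C)[C@H](C=C)[C@@]3(C)C(Sc4ccccc4)=CCC(C)(C)C23
F3 | step 14 | tert-butyl 9β-(2-chloroethyl)-6α-hydroxy-4,4,10β-trimethyl-5αH-octal-7-ene-8-carboxylate | O[C@H]1C=C(C(=O)OC(C)(C)C)[C@H](CCCl)[C@@]2(C)CCCC(C)(C)[C@H]12
F4 | step 15 | α-alkyl-α-(phenylsulfanyl)-γ-butyrolactone from 27 (C13 epimers) | CC[C@@H](C)C(=O)O[C@H]1C=C(C(=O)OC(C)(C)C)[C@H](CCC2(Sc3ccccc3)CCOC2=O)[C@@]2(C)CCCC(C)(C)[C@H]12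
F5 | step 15 | corresponding sulfoxide | CC[C@@H](C)C(=O)O[C@H]1C=C(C(=O)OC(C)(C)C)[C@H](CCC2(S(=O)c3ccccc3)CCOC2=O)[C@@]2(C)CCCC(C)(C)[C@H]12
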